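The data are simulated on assumed constants; noise was put on by code.

Of the L charged, Q read 34% in the dusk run and 32% in the summer run at 1.67 d, and then sank. E stood at 1.10 equivalents, so L was the limiting reagent.

| flask | L | E | X | remark | time |
|---|---|---|---|---|---|
| dusk | 0.033 M | 0.0363 M | 33 µM | run made earlier |  |
| summer | 0.033 M | 0.0363 M | 50 µM | run made earlier |  |
| flask | 0.033 M | 0.0363 M | 66 µM |  | 4.0 d |

| run | time / d | Q / % |
|---|---|---|
| dusk | 0.333 | 1 |
| dusk | 0.500 | 7 |
| dusk | 0.833 | 16 |
| dusk | 1.25 | 25 |
| dusk | 1.67 | 34 |
| dusk | 2.50 | 33 |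
| dusk | 4.00 | 30 |
| summer | 0.333 | 2 |
| summer | 0.500 | 11 |
| summer | 0.833 | 17 |
| summer | 1.25 | 27 |
| summer | 1.67 | 32 |
| summer | 2.50 | 28 |
| summer | 4.00 | 24 |

(readings scatter by 2 percentage points)

- the best time, 4.0 d at the latest, for Q
- the amount of Q, in percent of the L charged, at that time

- as a solid, counted per litre of solution: L
- at the start none of L is in solution

I asked first what each number would move. Raising X from 33 µM to 50 µM shifted the peak reading by 2 percentage points, about the size of the scatter, so a poor X would do the height little harm. The last readings, however, differed by 6 points, more than the scatter of one reading.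

I therefore counted the tail of each run by the catalyst dose, the X charged times the time elapsed, and assumed that equal doses after the peak give equal Q:

dusk, last reading: 132 µM·d

same dose in the flask: 2.00 d

So my own reckoning put the flask near 30% at 2.00 d, a point on its tail, with its best earlier.

The forecast gave 30% at 1.7 d, holding that “Q loss is catalysed”.

The flask gave 31.6% at 1.43 d.

    J + X → X + D (k = 0.336 M⁻¹ s⁻¹)
    E + X + D → X + Q (k = 87.2 M⁻² s⁻¹)
    Q + X ⇌ G + X, rate k3*[X]*[Q] forward; the back reaction follows from the equilibrium constant (K = 3.10, k = 0.404 M⁻¹ s⁻¹)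
    L ⇌ J, rate k4*(cs4 - [J]) while solid is left; crystals form when [J] > cs4 (solubility = 31.0 mM, k = 1.66 × 10⁻⁵ s⁻¹)

In the flask Q passed into G with a forward half-life of 0.30 d, with the other concentrations as charged, which is short against 4.0 d. At 2.00 d, the dose of the last dusk reading, the flask held 28.9% Q where the dusk run had read 30%. At 4.00 d the flask had taken a dose of 264 µM·d and held 24.7%. The neighbour flask with 0.013 M of L, at the same X and the same dose, held 24.5% of its own smaller charge.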